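Take the flask early. It holds substrate and partner, and these are the charges, the earlier runs and the questions:

all flasks: substrate 25 mM
- beta: partner 0.74 equiv; run made earlier
- eta: partner 1.7 equiv; run made earlier
- flask: partner 1.10 equiv; time 2.5 d

| run | time / h | isomer of the product / % | target / % |
|---|---|---|---|
| beta | 0.500 | 15.9 | 25.9 |
| beta | 1.33 | 17.6 | 30.0 |
| beta | 3.00 | 18.2 | 25.1 |
| beta | 8.00 | 12.9 | 19.9 |
| beta | 20.0 | 8.6 | 11.1 |
| beta | 50.0 | 0 | 3.0 |
| eta | 0.500 | 28.1 | 44.5 |
| eta | 1.33 | 32.2 | 48.2 |
| eta | 3.00 | 27.2 | 42.3 |
| eta | 8.00 | 21.9 | 32.8 |
| eta | 20.0 | 12.0 | 15.7 |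
| eta | 50.0 | 2.8 | 4.3 |

(scatter of a reading: 1 percentage point)



- time up to 2.5 d at which isomer of the product stands highest
- the amount of isomer of the product, in percent of the substrate charged, at that time
- earliest time at which at least nineteen twentieths of that best amount are there
- latest time at which they still are, in d

In both runs target and isomer of the product rise and fall together. Carry one number from them. The split is isomer over target, summed over the readings of both runs, 0.652. Read so, isomer is 39.5% of the pair, target plus isomer.

At 1.33 h the pair reads 47.6% with 0.74 equiv of partner and 80.4% with 1.7 equiv, so the partner charge differs by a larger factor than the pair does. A power law through these two readings puts your flask, at 1.10 equiv, near 61.1%, so my figure for its best isomer is 24.1%, around that time. Do not wait out the full 2.5 d: the eta run has fallen to 2.8% of isomer by 50.0 h.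

The forecast, higher than my figure, says 25% at 0.055 d, with the window from 0.7 h to 0.1 d, noting that “Their ratio stays near 0.6”. The flask gives 25.1% at 0.0526 d, with the window from 0.714 h to 0.102 d.

    substrate + partner ⇌ target (K = 140 L mol⁻¹, k = 2.20 L mol⁻¹ min⁻¹)
    partner → decomposed reagent (k = 0.00520 min⁻¹)
    target ⇌ isomer of the product (K = 0.660, k = 0.110 min⁻¹)

At 0.0526 d the flask's 38.0% of target times the split gives 24.8% of isomer, and 25.1% stands there. Target and isomer relax into each other with a half-life of 0.0418 h, short against 2.5 d. The way back from isomer to target is the largest single effect on the best amount : the run without it reaches 87.3% against 25.1%. In the neighbour flask with 0.440 equiv of partner, 1.25% of target at 2.50 d times the split gives 0.815% of isomer, and 0.829% stands there.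

The numbers in the tables were generated by integration with made-up constants.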